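**Retrosynthetic overview**
1. Lactone C–O bond last: hydroxy ester → bridged seven-membered lactone, with the ester α-centre corrected by epimerisation.
2. Quaternary carbon bearing CH2O and the 4-methyl-3-oxopentyl chain ⇐ bridging ketone, via spiro-epoxide and Ti(III) radical conjugate addition to isopropyl vinyl ketone.
3. Cyclopentenol and cycloheptane in one step ⇐ intramolecular Ni-catalysed reductive [3+2] of a tethered terminal alkyne with an α-methylene cyclopentanone.
4. Spiro cyclopentanone and its quaternary stereocentre ⇐ catalytic enantioselective one-carbon ring expansion of methyl 3-oxocyclobutanecarboxylate by a piperidone α-diazo ketone (key step).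
5. Ring order: piperidine (bought) → cyclopentane (4→5 expansion) → cyclopentene and cycloheptane together → lactone.

Assumption: 3 (4-iodobut-1-yne carrying a TMS protecting group) and 17 are bought; locants in the text are those of the names given for 12 and 13.

**Step 1**
Reactants: 1 1-methylpiperidin-4-one
Product: 2 1-methylpiperidin-4-one N,N-dimethylhydrazone
Conditions: Me2NNH2, cat. AcOH, EtOH, reflux
Reagents that add atoms: 1,1-dimethylhydrazine, CN(C)N
Why: Hydrazone formation (Corey–Enders activation) gives an aza-enolate precursor that is mono-C-alkylated cleanly at low temperature; no stereocentre is formed.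

**Step 2**
Reactants: 2 1-methylpiperidin-4-one N,N-dimethylhydrazone; 3 (4-iodobut-1-yn-1-yl)trimethylsilane
Product: 5 1-methyl-3-[4-(trimethylsilyl)but-3-yn-1-yl]piperidin-4-one (racemate), via alkylated hydrazone 4 (not isolated)
Conditions: LDA, THF, −78 °C; 3, −78 → 0 °C; then 2 M aq HCl, rt; NaHCO3
Reagents that add atoms: water, O
Why: Aza-enolate alkylation of the symmetric hydrazone with the primary iodide (the silyl cap prevents acetylide formation) followed by acid hydrolysis; the new α-centre is racemic and epimerisable and is fixed only in step 7.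

**Step 3**
Reactants: 5 1-methyl-3-[4-(trimethylsilyl)but-3-yn-1-yl]piperidin-4-one
Product: 8 3-(but-3-yn-1-yl)-5-diazo-1-methylpiperidin-4-one (racemate), via trifluoroacetyl ketone 6 (not isolated), via silylated diazo ketone 7 (not isolated)
Conditions: LiHMDS, THF, −78 °C; CF3CO2CH2CF3; aq NH4Cl; then MsN3, Et3N, MeCN, rt; then K2CO3 (0.2 equiv), MeOH, rt
Reagents that add atoms: methanesulfonyl azide, CS(=O)(=O)N=[N+]=[N-]
Why: Detrifluoroacetylative diazo transfer (Danheiser variant of the Regitz reaction) at the kinetically enolised unsubstituted α-CH2, then carbonate/methanol cleaves the C–Si bond before the base-sensitive spiro-diketone exists.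

**Step 4**
Reactants: 9 3-oxocyclobutane-1-carboxylic acid
Product: 10 methyl 3-oxocyclobutane-1-carboxylate
Conditions: MeI, K2CO3, acetone, rt
Reagents that add atoms: iodomethane, CI
Why: Carboxylate O-alkylation (SN2) masks the acid, which would otherwise be esterified by the diazo compound; no stereocentre.

**Step 5**
Reactants: 8 3-(but-3-yn-1-yl)-5-diazo-1-methylpiperidin-4-one; 10 methyl 3-oxocyclobutane-1-carboxylate
Product: 12 methyl (5R)-9-(but-3-yn-1-yl)-7-methyl-4,10-dioxo-7-azaspiro[4.5]decane-2-carboxylate (epimer mixture at C-2 and C-9), via ammonium triflate 11 (not isolated)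
Conditions: TfOH (1.0 equiv), CH2Cl2, −78 °C; then 10 (1.5 equiv), Sc(OTf)3 (10 mol %), chiral N,N′-dioxide ligand (12 mol %), 4 Å MS, −30 → 0 °C; aq NaHCO3
Reagents that add atoms: none
Why: Proposed new method: the Sc(III)-activated strained cyclobutanone is attacked by the nucleophilic diazo carbon of the cyclic α-diazo ketone (amine masked as its ammonium salt), and 1,2-shift of a ring CH2 with loss of N2 (Tiffeneau–Demjanov-type, not pericyclic) expands the four-ring to the spiro cyclopentanone, the chiral ligand selecting the face of the diazo carbon and so setting the quaternary spiro centre (either CH2 may migrate, giving only ester epimers); the closest known reactions are Lewis-acid ring expansion of cyclobutanones with α-alkyl-α-diazo esters and Sc/N,N′-dioxide-catalysed asymmetric homologation of ketones with α-diazo esters.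

**Step 6**
Reactants: 12 methyl (5R)-9-(but-3-yn-1-yl)-7-methyl-4,10-dioxo-7-azaspiro[4.5]decane-2-carboxylate
Product: 13 methyl (5S)-9-(but-3-yn-1-yl)-7-methyl-3-methylidene-4,10-dioxo-7-azaspiro[4.5]decane-2-carboxylate (same spatial arrangement at C-5; the descriptor changes with CIP priority)
Conditions: (CH2O)n, PhNHMe·TFA, THF, 65 °C; used at once
Reagents that add atoms: formaldehyde (as paraformaldehyde), C=O
Why: Mannich-type α-methylenation occurs only at the cyclopentanone α-CH2, because the piperidone α-carbons are quaternary and tertiary; no new stereocentre.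

**Step 7**
Reactants: 13 methyl (5S)-9-(but-3-yn-1-yl)-7-methyl-3-methylidene-4,10-dioxo-7-azaspiro[4.5]decane-2-carboxylate
Product: 14 tetracyclic keto alcohol (8-methyl-8-azabicyclo[4.3.1]decan-10-one core; C-2 is a tertiary carbinol with a CO2Me-bearing cyclopentane fused on C1–C2 and a cyclopentene on C2–C3; OH cis to the ring-fusion H and to the CH2N arm)
Conditions: Ni(cod)2 (20 mol %), PBu3 (40 mol %), Et3B (3 equiv), THF/MeOH 8:1, 50 °C, 2 mM, slow addition
Reagents that add atoms: none
Why: Nickel-catalysed reductive [3+2] cycloaddition of enone and alkyne (oxidative cyclisation, protonation of the nickel enolate by MeOH, alkenyl–Ni addition to the cyclopentanone carbonyl, Et3B turnover): the tether from C-9 forces the alkenyl carbon onto the carbonyl face syn to the piperidone C=O carbon, so carbinol, cis ring-fusion CH and bridgehead are set together, and the labile C-9 epimers funnel to the one that can bridge.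

**Step 8**
Reactants: 14 tetracyclic keto alcohol
Product: 15 trimethylsilyl ether of 14
Conditions: 1-(trimethylsilyl)imidazole, CH2Cl2, 40 °C
Reagents that add atoms: 1-(trimethylsilyl)imidazole, C[Si](C)(C)n1ccnc1
Why: Silylation of the tertiary alcohol blocks retro-aldol cleavage of the β-hydroxy ketone under the ylide conditions and later prevents γ-lactonisation onto this oxygen.

**Step 9**
Reactants: 15 trimethylsilyl ether of 14
Product: 16 spiro-epoxide at the former bridging ketone carbon (either epoxide configuration)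
Conditions: Me3S+ I−, n-BuLi, THF, −10 °C; then 15, −10 °C → rt
Reagents that add atoms: trimethylsulfonium iodide, C[S+](C)C.[I-]
Why: Corey–Chaykovsky epoxidation works because the bridging ketone cannot enolise (quaternary and bridgehead α-carbons) and so only adds the ylide; the epoxide configuration is irrelevant as it is erased in step 10.

**Step 10**
Reactants: 16 spiro-epoxide; 17 4-methylpent-1-en-3-one
Product: 18 primary alcohol with the new quaternary carbon bearing CH2OH and the 4-methyl-3-oxopentyl chain (silyl ether and methyl ester retained; ester carbon epimer mixture)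
Conditions: Cp2TiCl2 (0.3 equiv), Zn dust (3 equiv), 2,4,6-collidine·HCl (3.5 equiv), 17 (6 equiv), THF, rt
Reagents that add atoms: none
Why: Titanocene(III) reductive epoxide opening (Nugent–RajanBabu, catalytic in Ti) gives the tertiary β-titanoxy radical, which undergoes Giese addition to the enone from the less hindered piperidine-bridge face, placing the side chain syn to the nitrogen bridge and CH2O on the carbocycle side as in the target.

**Step 11**
Reactants: 18 primary alcohol with the quaternary carbon
Product: 20 CNP0242289.1 (target), via silylated lactone 19 (not isolated)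
Conditions: DBU (1.5 equiv), PhMe, 4 Å MS, 90 °C; then AcOH/THF/H2O 3:1:1, rt
Reagents that add atoms: none
Why: Base-mediated lactonisation (transesterification) in which DBU epimerises the ester α-carbon and only the epimer cis to the CH2OH arm can close the bridged seven-membered lactone, which sets that centre, while the silyl ether blocks the competing γ-lactone and is then removed by mild acid.

**Compound list**
1 | 1-methylpiperidin-4-one | CN1CCC(=O)CC1 | starting material
2 | 1-methylpiperidin-4-one N,N-dimethylhydrazone | CN1CCC(=NN(C)C)CC1 | intermediate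
3 | (4-iodobut-1-yn-1-yl)trimethylsilane | C[Si](C)(C)C#CCCI | starting material
4 | N,N-dimethylhydrazone of 5 (racemate) | CN1CCC(=NN(C)C)C(CCC#C[Si](C)(C)C)C1 | intermediate
5 | 1-methyl-3-[4-(trimethylsilyl)but-3-yn-1-yl]piperidin-4-one (racemate) | CN1CCC(=O)C(CCC#C[Si](C)(C)C)C1 | intermediate
6 | 1-methyl-3-(trifluoroacetyl)-5-[4-(trimethylsilyl)but-3-yn-1-yl]piperidin-4-one | CN1CC(CCC#C[Si](C)(C)C)C(=O)C(C(=O)C(F)(F)F)C1 | intermediate
7 | 3-diazo-1-methyl-5-[4-(trimethylsilyl)but-3-yn-1-yl]piperidin-4-one | CN1CC(CCC#C[Si](C)(C)C)C(=O)C(=[N+]=[N-])C1 | intermediate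
8 | 3-(but-3-yn-1-yl)-5-diazo-1-methylpiperidin-4-one (racemate) | CN1CC(CCC#C)C(=O)C(=[N+]=[N-])C1 | intermediate
9 | 3-oxocyclobutane-1-carboxylic acid | OC(=O)C1CC(=O)C1 | starting material
10 | methyl 3-oxocyclobutane-1-carboxylate | COC(=O)C1CC(=O)C1 | intermediate
11 | 3-(but-3-yn-1-yl)-5-diazo-1-methyl-4-oxopiperidin-1-ium triflate | C[NH+]1CC(CCC#C)C(=O)C(=[N+]=[N-])C1.[O-]S(=O)(=O)C(F)(F)F | intermediate
12 | methyl (5R)-9-(but-3-yn-1-yl)-7-methyl-4,10-dioxo-7-azaspiro[4.5]decane-2-carboxylate (C-2 and C-9 epimers) | COC(=O)C1C[C@]2(C(=O)C1)CN(C)CC(CCC#C)C2=O | intermediate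
13 | methyl (5S)-9-(but-3-yn-1-yl)-7-methyl-3-methylidene-4,10-dioxo-7-azaspiro[4.5]decane-2-carboxylate (C-2 and C-9 epimers) | COC(=O)C1C[C@]2(C(=O)C1=C)CN(C)CC(CCC#C)C2=O | intermediate
14 | tetracyclic keto alcohol (bridging ketone, tertiary allylic OH cis to ring-fusion H, methyl ester epimers) | COC(=O)C3C[C@@]4(C2=O)CN(C)C[C@H]2CCC1=CC[C@H]3[C@@]14O | intermediate
15 | trimethylsilyl ether of 14 | COC(=O)C3C[C@@]4(C2=O)CN(C)C[C@H]2CCC1=CC[C@H]3[C@@]14O[Si](C)(C)C | intermediate
16 | spiro-epoxide of 15 (epoxide carbon unassigned) | COC(=O)C3C[C@@]4(C25CO5)CN(C)C[C@H]2CCC1=CC[C@H]3[C@@]14O[Si](C)(C)C | intermediate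
17 | 4-methylpent-1-en-3-one | CC(C)C(=O)C=C | starting material
18 | hydroxymethyl keto ester with the quaternary carbon (silyl ether, ester epimers) | COC(=O)C3C[C@@]4([C@@]2(CO)CCC(=O)C(C)C)CN(C)C[C@H]2CCC1=CC[C@H]3[C@@]14O[Si](C)(C)C | intermediate
19 | O-trimethylsilyl ether of the target lactone | CC(C)C(=O)CC[C@]12COC(=O)[C@@H]3C[C@]14CN(C)C[C@H]2CCC1=CC[C@H]3[C@@]14O[Si](C)(C)C | intermediate
20 | CNP0242289.1 | CC(C)C(=O)CC[C@]12COC(=O)[C@@H]3C[C@]14CN(C)C[C@H]2CCC1=CC[C@H]3[C@@]14O | target

**Totals and risks**
Total steps: 11. Longest linear sequence: 10 (steps 1–3 and 5–11).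

Step 5 (the new enantioselective ring expansion) may fail through a sluggish diazo ketone, catalyst inhibition by the ammonium group or poor face selection. The fallback uses known chemistry and no ring expansion; it sets out from 5 and replaces steps 3–5. Claisen formylation at the free α-CH2 (HCO2Et, NaH) gives the α-formyl ketone F1. C-allylation with methyl 2-(bromomethyl)acrylate (K2CO3, acetone) gives the quaternary keto aldehyde F2. Rh(I)-catalysed intramolecular alkene hydroacylation ([Rh(dppe)]BF4, amine as HBF4 salt) closes the cyclopentanone to the racemic silylated spiro-diketone F3. TBAF/AcOH removes the silyl cap to give the racemic spiro-diketone F4. Resolution of the amine through its di-p-toluoyl-tartrate salt (or chiral SFC) leaves the (5S)-enantiomer F5 behind, and the route is rejoined at 12.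

Step 7 (Ni reductive [3+2] through a ten-membered pre-cyclisation) may give oligomers or simple reductive coupling instead. The fallback sets out from 12. Tsuji–Trost allylation of the kinetic cyclopentanone enolate (LiHMDS; allyl acetate, Pd(PPh3)4) gives the allyl ketone F6. Markovnikov hydroiodination of the alkyne (NaI, TMSCl, H2O, MeCN) gives the 2-iodoalkene F7. Intramolecular Nozaki–Hiyama–Kishi addition (CrCl2, cat. NiCl2, DMF) closes the cycloheptane to the tertiary allylic alcohol F8; only the allyl epimer cis to the new ring is carried on. Ring-closing metathesis (Grubbs II, amine as TsOH salt) forms the cyclopentene and the route is rejoined at 14.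

Step 10 (Ti(III) Giese addition at a carbon flanked by a quaternary centre) may give deoxygenation or simple reduction. The fallback sets out from 15. Wittig methoxymethylenation (Ph3P=CHOMe) gives the enol ether F9. Hg(OAc)2-assisted hydrolysis in aqueous THF gives the aldehyde F10. DBU-catalysed Michael addition of its enolate to 17, from the same piperidine-side face, gives the quaternary keto aldehyde F11. Selective aldehyde reduction (NaBH4, MeOH, −78 °C) rejoins the route at 18.

**Further compounds**
F1 | step 5 | 1-methyl-4-oxo-5-[4-(trimethylsilyl)but-3-yn-1-yl]piperidine-3-carbaldehyde | CN1CC(CCC#C[Si](C)(C)C)C(=O)C(C=O)C1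
F2 | step 5 | methyl 2-({3-formyl-1-methyl-4-oxo-5-[4-(trimethylsilyl)but-3-yn-1-yl]piperidin-3-yl}methyl)prop-2-enoate | COC(=O)C(=C)CC1(C=O)CN(C)CC(CCC#C[Si](C)(C)C)C1=O
F3 | step 5 | racemic methyl 7-methyl-4,10-dioxo-9-[4-(trimethylsilyl)but-3-yn-1-yl]-7-azaspiro[4.5]decane-2-carboxylate | COC(=O)C1CC2(C(=O)C1)CN(C)CC(CCC#C[Si](C)(C)C)C2=O
F4 | step 5 | racemic methyl 9-(but-3-yn-1-yl)-7-methyl-4,10-dioxo-7-azaspiro[4.5]decane-2-carboxylate | COC(=O)C1CC2(C(=O)C1)CN(C)CC(CCC#C)C2=O
F5 | step 5 | methyl (5S)-9-(but-3-yn-1-yl)-7-methyl-4,10-dioxo-7-azaspiro[4.5]decane-2-carboxylate | COC(=O)C1C[C@@]2(C(=O)C1)CN(C)CC(CCC#C)C2=O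
F6 | step 7 | methyl (5R)-9-(but-3-yn-1-yl)-7-methyl-4,10-dioxo-3-(prop-2-en-1-yl)-7-azaspiro[4.5]decane-2-carboxylate | COC(=O)C1C[C@]2(C(=O)C1CC=C)CN(C)CC(CCC#C)C2=O
F7 | step 7 | methyl (5R)-9-(3-iodobut-3-en-1-yl)-7-methyl-4,10-dioxo-3-(prop-2-en-1-yl)-7-azaspiro[4.5]decane-2-carboxylate | COC(=O)C1C[C@]2(C(=O)C1CC=C)CN(C)CC(CCC(I)=C)C2=O
F8 | step 7 | tricyclic tertiary allylic alcohol with exocyclic methylene on the cycloheptane and cis allyl group on the cyclopentane | COC(=O)C3C[C@@]4(C2=O)CN(C)C[C@H]2CCC(=C)[C@]4(O)[C@@H]3CC=C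
F9 | step 10 | methoxymethylidene derivative of 15 | COC(=O)C3C[C@@]4(C2=COC)CN(C)C[C@H]2CCC1=CC[C@H]3[C@@]14O[Si](C)(C)C
F10 | step 10 | one-carbon homologated aldehyde of 15 | COC(=O)C3C[C@@]4(C2C=O)CN(C)C[C@H]2CCC1=CC[C@H]3[C@@]14O[Si](C)(C)C
F11 | step 10 | quaternary keto aldehyde (formyl analogue of 18) | COC(=O)C3C[C@@]4([C@@]2(C=O)CCC(=O)C(C)C)CN(C)C[C@H]2CCC1=CC[C@H]3[C@@]14O[Si](C)(C)C
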